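What I started from was how slowly the target crept late in the runs. In the south-east run it went only from 18.5% at 1.67 d to 19.1% at 5.00 d, while starting material fell from 50.0% to 31.4%. Coupling partner, charged at half the molarity of starting material, looked like the limiting reagent, so I assumed that the rate at half conversion sat on the tail of its dying supply.

all flasks: starting material 0.80 M

| run | coupling partner | free catalyst | remark |
|---|---|---|---|
| south-west | 0.40 M | 40 mM | run made earlier |
| south-east | 0.40 M | 160 mM | run made earlier |
| north-west | 0.80 M | 80 mM | run made earlier |
| flask | 0.400 M | 80 mM |  |

| run | time / d | target / % | starting material / % |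
|---|---|---|---|
| south-west | 0.417 | 2.7 | 83.8 |
| south-west | 0.625 | 4.6 | 77.4 |
| south-west | 1.04 | 6.7 | 68.1 |
| south-west | 1.67 | 8.4 | 56.7 |
| south-west | 3.00 | 9.1 | 44.2 |
| south-west | 5.00 | 10.4 | 34.9 |
| south-east | 0.417 | 8.1 | 74.6 |
| south-east | 0.625 | 12.2 | 68.2 |
| south-east | 1.04 | 15.9 | 57.8 |
| south-east | 1.67 | 18.5 | 50.0 |
| south-east | 3.00 | 18.5 | 39.2 |
| south-east | 5.00 | 19.1 | 31.4 |
| north-west | 0.417 | 6.5 | 78.5 |
| north-west | 1.25 | 17.3 | 57.1 |
| north-west | 2.50 | 19.8 | 42.1 |
| north-west | 4.00 | 20.8 | 34.9 |
| north-west | 5.00 | 19.7 | 30.5 |

(each reading ± 0.5 percentage points)



- apparent order in free catalyst when 50% of the starting material are converted (percent change of the rate of making target for one percent more free catalyst charged)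
- apparent order in coupling partner when 50% of the starting material are converted (percent change of the rate of making target for one percent more coupling partner charged)
- factor on the rate of making target when 50% of the starting material are converted if free catalyst is charged twice over

I defined the tail constant k as the fraction of the gap between target and plateau that closes per day. The south-east readings put it at 1.98 d⁻¹, a reading that carries their scatter. On such a tail, doubling coupling partner doubles the rate at a fixed time. It also brings half conversion forward by some interval Δt, where the rate has fallen less. Averaged over that doubling, the order in coupling partner is therefore one plus kΔt/ln 2.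

The twice-charged flask is the north-west run. A straight chord overshoots on a decay that bends like these readings, so I interpolated in the reciprocal of starting material and read half conversion there at about 1.75 d, an estimate that carries the scatter. With Δt at zero, the lower bound is 1. The flask has more catalyst than the south-west run, which by the same interpolation took about 2.30 d, so I took 2.58 as the upper bound. Placing the flask midway between the south-west and south-east times, at 1.99 d, I committed to 1.68.

The forecast gave 0.6 for coupling partner, 0.5 for catalyst and a factor of 1.42, calling its slopes “all rough because they sit on the flattening tails”. Its order in coupling partner lies below my bracket.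

The simulation gave 2.4, inside the bracket but above my figure, with 0.87 for catalyst and a factor of 2.01.

    coupling partner + free catalyst ⇌ catalyst intermediate A (K = 7.60 M⁻¹, k = 0.0200 M⁻¹ min⁻¹)
    catalyst intermediate A ⇌ released group + catalyst intermediate B (K = 0.240 M, k = 0.0120 min⁻¹)
    starting material + catalyst intermediate B → catalyst intermediate C (k = 0.00890 M⁻¹ min⁻¹)
    catalyst intermediate C ⇌ free catalyst + target (K = 0.340 M, k = 0.00450 min⁻¹)
    coupling partner → decomposed reagent (k = 0.00110 min⁻¹)
    2 starting material → self-condensation product (k = 1.50 × 10⁻⁴ M⁻¹ min⁻¹)

Carried from 2.05 d to 5.85 d in this flask, k predicts a rate ratio of 5.31 × 10⁻⁴, and the flask gave 5.0 × 10⁻⁴. With twice the coupling partner, the time to half conversion changed by a factor of 0.817, so the rule gives 2.07 against 2.4. In this flask, the making of catalyst intermediate A had 91% of its turnover behind it at 1.00 d, and coupling partner stood at 0.317% by 2.50 d. The loss of starting material to self-condensation product continued after that, and the target stayed at 14.3% while self-condensation product reached 50.3% at 5.00 d.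

All runs are calculated from invented constants; noise was put on by code.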